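**Retrosynthetic overview**

1. Numbering: ring A carries the ether oxygen at C1, the chain at C3 and OH at C5; ring B carries the ether oxygen at C1', OH at C2' and C5', and the chain at C3'; chain carbons are C1–C14 counted from ring A.
2. The strategy rests on the (CH2)14 chain joining ring A C3 to ring B C3', which has no functional group and whose length is 14 = 3 + 8 + 3. It is cut at chain C3–C4 and C11–C12 into two but-3-enyl arms (less their =CH2 ends) plus all eight carbons of cis-cyclooctene. One ring-expansion metathesis makes both bonds and the 21-membered ring; hydrogenation and BBr3 demethylation finish.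
3. The bis(butenyl) diaryl ether comes from a dibromo diaryl ether by double Negishi butenylation.
4. The dibromo diaryl ether comes from 3-bromo-5-methoxyphenol and 1-bromo-3-iodo-2,5-dimethoxybenzene by iodide-selective Ullmann coupling; the bromo-iodoarene comes from 2,6-dibromo-4-methoxyphenol by O-methylation and mono bromine–lithium exchange with iodine quench.
5. Ring order: rings A and B are bought; the macrocycle is the only ring formed (step 5).

Key step: step 5

Remark: the target has no stereocentre; the alkenes of 10, 11 and 12 are expected as E/Z mixtures, are drawn E for definiteness, and are removed in step 6.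

**Step 1**
Reactants: 1 2,6-dibromo-4-methoxyphenol
Product: 2 1,3-dibromo-2,5-dimethoxybenzene
Conditions: MeI (1.5 equiv), K2CO3 (2 equiv), DMF, 40 °C
Reagents that add atoms: iodomethane, CI
Why: Williamson O-methylation, in which the acidic di-ortho-bromo phenol is fully deprotonated by K2CO3 and iodomethane is small enough to alkylate the flanked oxygen.

**Step 2**
Reactants: 2 1,3-dibromo-2,5-dimethoxybenzene
Product: 4 1-bromo-3-iodo-2,5-dimethoxybenzene, via (3-bromo-2,5-dimethoxyphenyl)lithium 3 (not isolated)
Conditions: n-BuLi (1.0 equiv), THF, −78 °C, 30 min; then I2 (1.1 equiv) in THF, −78 °C to rt; aq. Na2S2O3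
Reagents that add atoms: iodine, [I][I]
Why: Bromine–lithium exchange then iodinolysis, in which one equivalent of n-BuLi exchanges only one of the two equivalent bromides, the aryllithium is held by the ortho methoxy group and has no ortho leaving group, and iodine converts it into an aryl iodide that differs in reactivity from the remaining bromide.

**Step 3**
Reactants: 4 1-bromo-3-iodo-2,5-dimethoxybenzene (1.2 equiv); 5 3-bromo-5-methoxyphenol
Product: 6 1-bromo-3-(3-bromo-5-methoxyphenoxy)-2,5-dimethoxybenzene
Conditions: CuI (10 mol %), picolinic acid (20 mol %), K3PO4 (2 equiv), DMSO, 80 °C, argon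
Reagents that add atoms: none
Why: Ullmann diaryl ether coupling, in which the ligated copper phenoxide reacts with aryl iodides far faster than with aryl bromides at 80 °C, so only the C–I bond of 4 should be replaced and the bromides of 4, of the electron-rich phenoxide of 5 and of the product should stay.

**Step 4**
Reactants: 6 1-bromo-3-(3-bromo-5-methoxyphenoxy)-2,5-dimethoxybenzene
Product: 8 1-(but-3-enyl)-3-[3-(but-3-enyl)-2,5-dimethoxyphenoxy]-5-methoxybenzene, via ring A monobutenyl bromide 7 (not isolated)
Conditions: but-3-enylzinc bromide (commercial 0.5 M in THF, 3 equiv), Pd(OAc)2 (4 mol %), SPhos (8 mol %), THF, 50 °C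
Reagents that add atoms: but-3-enylzinc bromide, C=CCC[Zn]Br
Why: Negishi coupling, in which a primary alkylzinc halide transmetalates and reductively eliminates on the SPhos-ligated palladium faster than β-hydride elimination, the unhindered ring A bromide is expected to react first and the excess reagent then carries the ortho-methoxy bromide of ring B through.

**Step 5**
Reactants: 8 1-(but-3-enyl)-3-[3-(but-3-enyl)-2,5-dimethoxyphenoxy]-5-methoxybenzene; 9 cis-cyclooctene (1.1 equiv)
Product: 12 tri-O-methyl 21-membered macrocyclic 3,11-diene (E/Z mixture; drawn 3E 11E), via ring A extended triene 10 (not isolated), via ring B extended triene 11 (not isolated)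
Conditions: RuCl2(=CHPh)(PCy3)(H2IMes) (second-generation Grubbs catalyst, 10 mol %), 1,4-benzoquinone (20 mol %), CH2Cl2 (2 mM in 8), 40 °C, argon sparge; 9 added by syringe pump over 8 h, then 12 h; ethyl vinyl ether quench
Reagents that add atoms: none
Why: The ruthenium alkylidene formed on a terminal butenyl arm of 8 (or the methylidene) opens strained cis-cyclooctene through a metallacyclobutane, giving the chain-extended species 10 or 11, whose new chain end then closes on the remaining butenyl arm with loss of ethene, so that chain C3=C4 and C11=C12 are formed. The closest known reaction type is ring-expansion metathesis, that is ring-opening cross-metathesis of a cycloalkene with an acyclic diene followed by ring-closing metathesis. The one ring formed is the 21-membered macrocycle, closed by macrocyclic ring-closing metathesis between the chain-end alkene and the opposite arm at high dilution. No stereocentre is created, and the geometry of both alkenes is left uncontrolled because step 6 removes it. The selectivity needed is uptake of exactly one cyclooctene unit: direct closure of the two arms would give a 13-membered meta,meta-bridged ring with the C2' methoxy group of ring B and C2–H of ring A pushed into its interior, so zero insertion is penalised, while the reversible catalyst at 2 mM should funnel material to the smallest strain-free ring, which is the single-insertion ring, and slow addition of 1.1 equivalents of cyclooctene limits double insertion and polymerisation. Benzoquinone suppresses ruthenium hydride migration of the alkenes, which would shorten the chain.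

**Step 6**
Reactants: 12 tri-O-methyl 21-membered macrocyclic 3,11-diene
Product: 13 tri-O-methyl saturated macrocycle (ring A 5-methoxy-1,3-phenylene and ring B 2,5-dimethoxy-1,3-phenylene joined by the ether oxygen and a (CH2)14 chain)
Conditions: H2 (1 atm), 10% Pd/C, EtOAc, rt
Reagents that add atoms: none
Why: Heterogeneous catalytic hydrogenation saturates both disubstituted alkenes whatever their geometry, while aryl methyl ethers and the diaryl ether are inert under these conditions.

**Step 7**
Reactants: 13 tri-O-methyl saturated macrocycle
Product: 15 target triphenol macrocycle CNP0393720.0, via tris(dibromoboryl) ether 14 (not isolated)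
Conditions: BBr3 (6 equiv), CH2Cl2, −78 °C to rt; then degassed H2O, aq. Na2S2O4 wash, under argon
Reagents that add atoms: none
Why: Lewis acid ether cleavage, in which BBr3 complexes each methoxy oxygen and bromide attacks the methyl carbon, whereas the diaryl ether has no sp3 carbon to attack and survives; hydrolysis frees the three phenols and dithionite keeps the ring B hydroquinone reduced.

**Compound list**

1 | 2,6-dibromo-4-methoxyphenol | COc1cc(Br)c(O)c(Br)c1 | starting material
2 | 1,3-dibromo-2,5-dimethoxybenzene | COc1cc(Br)c(OC)c(Br)c1 | intermediate
3 | (3-bromo-2,5-dimethoxyphenyl)lithium | [Li]c1cc(OC)cc(Br)c1OC | intermediate (not isolated)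
4 | 1-bromo-3-iodo-2,5-dimethoxybenzene | COc1cc(Br)c(OC)c(I)c1 | intermediate
5 | 3-bromo-5-methoxyphenol | COc1cc(O)cc(Br)c1 | starting material
6 | 1-bromo-3-(3-bromo-5-methoxyphenoxy)-2,5-dimethoxybenzene | COc1cc(Br)cc(c1)Oc1cc(OC)cc(Br)c1OC | intermediate
7 | 1-bromo-3-[3-(but-3-enyl)-5-methoxyphenoxy]-2,5-dimethoxybenzene (ring A monobutenyl bromide) | COc1cc(CCC=C)cc(c1)Oc1cc(OC)cc(Br)c1OC | intermediate (not isolated)
8 | 1-(but-3-enyl)-3-[3-(but-3-enyl)-2,5-dimethoxyphenoxy]-5-methoxybenzene | COc1cc(CCC=C)cc(c1)Oc1cc(OC)cc(CCC=C)c1OC | intermediate
9 | cis-cyclooctene | C1CCC/C=C\CC1 | starting material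
10 | 1-(but-3-enyl)-3-[3-(dodeca-3,11-dienyl)-5-methoxyphenoxy]-2,5-dimethoxybenzene (ring A extended triene, drawn 3E) | COc1cc(CC/C=C/CCCCCCC=C)cc(c1)Oc1cc(OC)cc(CCC=C)c1OC | intermediate (not isolated)
11 | 1-(dodeca-3,11-dienyl)-3-[3-(but-3-enyl)-5-methoxyphenoxy]-2,5-dimethoxybenzene (ring B extended triene, drawn 3E) | COc1cc(CCC=C)cc(c1)Oc1cc(OC)cc(CC/C=C/CCCCCCC=C)c1OC | intermediate (not isolated)
12 | tri-O-methyl 21-membered macrocyclic diene, chain C3=C4 and C11=C12 (E/Z mixture, drawn E,E) | COc1cc2cc(c1)Oc1cc(OC)cc(c1OC)CC/C=C/CCCCCC/C=C/CC2 | intermediate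
13 | tri-O-methyl saturated 21-membered macrocycle | COc1cc2cc(c1)Oc1cc(OC)cc(c1OC)CCCCCCCCCCCCCC2 | intermediate
14 | tris(dibromoboryl) ether of the target | BrB(Br)Oc1cc2cc(c1)Oc1cc(OB(Br)Br)cc(c1OB(Br)Br)CCCCCCCCCCCCCC2 | intermediate (not isolated)
15 | CNP0393720.0: 21-membered diaryl ether macrocycle, ring A 5-hydroxy-1,3-phenylene, ring B 2,5-dihydroxy-1,3-phenylene, (CH2)14 chain | Oc1cc2cc(c1)Oc1cc(O)cc(c1O)CCCCCCCCCCCCCC2 | target

**Totals**

Total step count: 7. Longest linear sequence: 7 steps (1 to 15).

**Steps most likely to fail**

1. Step 5. The number of cyclooctene units taken up may not be controlled: the two arms may close directly without insertion, two or more units may be inserted, or ring-opening polymerisation of cyclooctene may outrun chain transfer. The result would be a set of ring-size homologues that is hard to separate, although wrong-sized fractions could be re-equilibrated with fresh catalyst. Fallback, setting out from 6 and coming back at 13: 6 would be coupled twice with oct-7-enylzinc bromide (from 8-bromooct-1-ene and LiCl-activated zinc dust; Pd(OAc)2, SPhos, THF, 50 °C) to give 1-(oct-7-enyl)-3-[2,5-dimethoxy-3-(oct-7-enyl)phenoxy]-5-methoxybenzene F1. Here the chain length is fixed by the arms (8 + 8 − 2 = 14), so ordinary two-component macrocyclic ring-closing metathesis (RuCl2(=CHPh)(PCy3)(H2IMes), CH2Cl2, 1 mM, 40 °C) should close the same 21-membered ring at chain C7=C8 with loss of ethene, giving the tri-O-methyl macrocyclic 7-ene F2. Hydrogenation of F2 over Pd/C as in step 6 gives 13.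

2. Step 3. Chemoselectivity between C–I and C–Br may be lost: copper may insert into the bromide of the phenol or of the product and give oligomeric ethers, or coupling at the ortho-methoxy iodide may be slow and accompanied by reductive loss of iodine. Fallback, setting out from 2 and coming back at 6: 2 would be lithiated as in step 2 and the aryllithium 3 trapped with B(OiPr)3, then aqueous HCl, to give (3-bromo-2,5-dimethoxyphenyl)boronic acid F3. Chan–Lam coupling of F3 with phenol 5 (Cu(OAc)2, pyridine, 4 Å molecular sieves, CH2Cl2, air, rt) forms the diaryl ether through an oxidative copper cycle at room temperature that does not touch aryl bromides, and gives 6.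

3. Step 4. The second coupling at the hindered ortho-methoxy bromide may stall, β-hydride elimination may lead to loss of bromine without coupling, or palladium hydride may move the terminal double bond into the arm, which would later shorten the chain in the metathesis. Fallback without palladium, setting out from 6 and coming back at 8: double bromine–lithium exchange (n-BuLi, 2.2 equiv, THF, −78 °C) and DMF quench would give 3-(3-formyl-5-methoxyphenoxy)-2,5-dimethoxybenzaldehyde F4. NaBH4 in MeOH reduces it to [3-[3-(hydroxymethyl)-5-methoxyphenoxy]-2,5-dimethoxyphenyl]methanol F5, and PBr3 in CH2Cl2 at 0 °C gives 1-(bromomethyl)-3-[3-(bromomethyl)-5-methoxyphenoxy]-2,5-dimethoxybenzene F6. Displacement of both benzylic bromides with allylmagnesium bromide (THF, 0 °C) builds each but-3-enyl arm at the benzylic CH2–CH2 bond and gives 8.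

**Further compounds**

F1 | step 5 | 1-(oct-7-enyl)-3-[2,5-dimethoxy-3-(oct-7-enyl)phenoxy]-5-methoxybenzene | COc1cc(CCCCCCC=C)cc(c1)Oc1cc(OC)cc(CCCCCCC=C)c1OC
F2 | step 5 | tri-O-methyl 21-membered macrocyclic 7-ene (drawn E) | COc1cc2cc(c1)Oc1cc(OC)cc(c1OC)CCCCCC/C=C/CCCCCC2
F3 | step 3 | (3-bromo-2,5-dimethoxyphenyl)boronic acid | OB(O)c1cc(OC)cc(Br)c1OC
F4 | step 4 | 3-(3-formyl-5-methoxyphenoxy)-2,5-dimethoxybenzaldehyde | COc1cc(C=O)cc(c1)Oc1cc(OC)cc(C=O)c1OC
F5 | step 4 | [3-[3-(hydroxymethyl)-5-methoxyphenoxy]-2,5-dimethoxyphenyl]methanol | COc1cc(CO)cc(c1)Oc1cc(OC)cc(CO)c1OC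
F6 | step 4 | 1-(bromomethyl)-3-[3-(bromomethyl)-5-methoxyphenoxy]-2,5-dimethoxybenzene | COc1cc(CBr)cc(c1)Oc1cc(OC)cc(CBr)c1OC
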